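**Retrosynthetic overview**

1. The route rests on the cyclopentane C3–C14–C13–C12–C11 with its quaternary C12. It is an isopentyl chain on C3 whose tertiary C12–H lies five atoms from C11, so C11–C12 is made by 1,5 C–H insertion of a C11 acyl carbenoid (temporary C10 ketone).
2. Before that, the cage (both seven-membered rings through C10–C11) is closed by one C3–C11 bond: C-alkylation of the ring A diketone by an endo C7 bromoacetyl group.
3. Ring A is annulated onto ring B by Effenberger double acylation with isopentylmalonyl dichloride. This passes the C7 configuration on to C1 and C5, after which C7 is inverted from exo to endo.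
4. Ring B comes from an asymmetric Diels–Alder reaction, Saegusa oxidation and cuprate addition (C8 gem-dimethyl).
5. Ring order: B, A, the two seven-membered cage rings, cyclopentane. Then C10 is deoxygenated (this sets C11), C5 is geranylated and C1 isobutyrylated.

Key step: step 15

Locants: C1 isobutyryl bridgehead, C2/C4 ketones flanking quaternary C3, C5 geranyl bridgehead, C6H2–C7H–C8Me2 rest of ring B, C9 bridging ketone, C10–C11 bridge from C7 to C3, C12Me2–C13H2–C14H2 rest of the cyclopentane (C14 on C3). Exo = away from the C2–C4 bridge, endo = towards C3.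

Remark 1: the sense of induction in step 2 is assumed to follow the usual model for this catalyst family; if the (1R) adduct forms, the (S)-catalyst is used.

Remark 2: the Effenberger bridge is assumed to form anti to the equatorial C7 ester (exo product), because a syn bridge would be 1,3-diaxial to the ester; this is why C7 is inverted in step 9.

Remark 3: O-methylation in step 8 is written at the less hindered O4; any O2 regioisomer has the same stereocentres, is carried along and converges with it in step 12.

**Route**

Step 1
Reactants: 1 (E)-pent-3-en-2-one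
Product: 2 (E)-2-[(triisopropylsilyl)oxy]penta-1,3-diene
Conditions: i-Pr3SiOSO2CF3, Et3N, Et2O, 0 °C
Reagents that add atoms: triisopropylsilyl trifluoromethanesulfonate, CC(C)[Si](OS(=O)(=O)C(F)(F)F)(C(C)C)C(C)C
Why: Soft enolisation on the CH3 side of the methyl ketone and O-silylation should give the cross-conjugated 2-silyloxy diene (silyl dienol ether formation).

Step 2
Reactants: 2 (E)-2-[(triisopropylsilyl)oxy]penta-1,3-diene; 3 2,2,2-trifluoroethyl acrylate
Product: 4 2,2,2-trifluoroethyl (1S,2R)-2-methyl-4-[(triisopropylsilyl)oxy]cyclohex-3-ene-1-carboxylate (cis)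
Conditions: (R)-3,3-diphenyl-1-(2-methylphenyl)tetrahydropyrrolo[1,2-c][1,3,2]oxazaborole activated with HN(SO2CF3)2 (10 mol%), CH2Cl2, −78 °C
Reagents that add atoms: none
Why: Asymmetric Diels–Alder reaction under chiral oxazaborolidinium catalysis, in which the 2-silyloxy group (para) and the terminal methyl (ortho) direct the same regiochemistry, the endo transition state gives the cis adduct and the exposed face of the boron-bound acrylate sets C7 (the ester carbon) as S.

Step 3
Reactants: 4 Diels–Alder adduct
Product: 5 2,2,2-trifluoroethyl (1S)-2-methyl-4-oxocyclohex-2-ene-1-carboxylate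
Conditions: Pd(OAc)2 (1.05 equiv), MeCN, 25–40 °C
Reagents that add atoms: none
Why: Saegusa oxidation, in which the silyl enol ether forms an oxa-allyl complex of divalent palladium and β-hydride loss from C8–H gives the C1=C8 enone under neutral conditions that should leave the C7 stereocentre untouched.

Step 4
Reactants: 5 enone ester
Product: 6 2,2,2-trifluoroethyl (1S)-2,2-dimethyl-4-[(trimethylsilyl)oxy]cyclohex-3-ene-1-carboxylate
Conditions: Me2CuLi, Me3SiCl, THF, −78 °C
Reagents that add atoms: lithium dimethylcuprate, C[Cu-]C.[Li+]; chlorotrimethylsilane, C[Si](C)(C)Cl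
Why: Silyl-chloride-accelerated conjugate addition of the cuprate builds the quaternary C8 gem-dimethyl carbon and traps the enolate regiospecifically as the C9=C1 silyl enol ether, the ester being inert at −78 °C.

Step 5
Reactants: 7 diethyl 2-(3-methylbutyl)propanedioate (diethyl isopentylmalonate)
Product: 8 2-(3-methylbutyl)propanedioic acid
Conditions: KOH, EtOH–H2O, reflux; then HCl (aq), 0 °C
Reagents that add atoms: potassium hydroxide, [K+].[OH-]
Why: Plain saponification of both esters, with cold acidification so that the malonic acid does not decarboxylate.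

Step 6
Reactants: 8 2-(3-methylbutyl)propanedioic acid
Product: 9 2-(3-methylbutyl)propanedioyl dichloride
Conditions: (COCl)2, DMF (cat.), CH2Cl2, 25 °C
Reagents that add atoms: oxalyl chloride, ClC(=O)C(Cl)=O
Why: Standard conversion of a diacid into its dichloride through the chloroiminium activator, used crude after evaporation.

Step 7
Reactants: 6 silyl enol ether of ring B; 9 isopentylmalonyl dichloride
Product: 10 2,2,2-trifluoroethyl (7S)-4-hydroxy-8,8-dimethyl-3-(3-methylbutyl)-2,9-dioxobicyclo[3.3.1]non-3-ene-7-carboxylate (enol of the 2,4,9-trione, ester exo)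
Conditions: Et2O, −20 to 25 °C, 24 h; aqueous work-up; chromatography
Reagents that add atoms: none
Why: Effenberger cyclisation, in which the enol ether is C-acylated at C1 and then at C5 so that the malonyl unit bridges the two α-carbons diaxially on the face anti to the equatorial C7 ester; this fixes C1 and C5 relative to C7, and any minor endo isomer is removed here because it would enter the enantiomeric series after step 9.

Step 8
Reactants: 10 bicyclic enol-trione exo ester
Product: 11 2,2,2-trifluoroethyl (7S)-4-methoxy-8,8-dimethyl-3-(3-methylbutyl)-2,9-dioxobicyclo[3.3.1]non-3-ene-7-carboxylate (ester exo)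
Conditions: Me3SiCHN2, MeOH–toluene, 0 °C
Reagents that add atoms: (trimethylsilyl)diazomethane, C[Si](C)(C)C=[N+]=[N-]
Why: O-methylation of the vinylogous acid masks the acidic, nucleophilic diketone so that it survives base, acid chloride formation and diazomethane in steps 9–11.

Step 9
Reactants: 11 exo ester methyl enol ether
Product: 12 2,2,2-trifluoroethyl (7R)-4-methoxy-8,8-dimethyl-3-(3-methylbutyl)-2,9-dioxobicyclo[3.3.1]non-3-ene-7-carboxylate (ester endo, towards C3)
Conditions: KN(SiMe3)2 (2.2 equiv), THF, −78 to −40 °C; then AcOH, −78 °C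
Reagents that add atoms: none
Why: Epimerisation by kinetic protonation, in which the ester enolate makes C7 planar and the proton can only arrive from the open exo face, since the endo face lies against ring A, so H ends exo and the ester endo while C1 and C5 keep the absolute configuration.

Step 10
Reactants: 12 endo ester
Product: 13 (7R)-4-methoxy-8,8-dimethyl-3-(3-methylbutyl)-2,9-dioxobicyclo[3.3.1]non-3-ene-7-carboxylic acid (endo)
Conditions: LiOH, H2O2 (30%), THF–H2O, 0 °C; Na2SO3 (aq); HCl (aq) to pH 3
Reagents that add atoms: hydrogen peroxide, OO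
Why: Hydroperoxide-assisted hydrolysis of the activated trifluoroethyl ester, in which the weakly basic, strongly nucleophilic hydroperoxide cleaves the hindered ester faster than C7 can enolise, so the endo configuration is kept.

Step 11
Reactants: 13 endo acid
Product: 15 (7R)-7-(2-diazoacetyl)-4-methoxy-8,8-dimethyl-3-(3-methylbutyl)bicyclo[3.3.1]non-3-ene-2,9-dione, via acid chloride 14 (not isolated)
Conditions: Me2C=C(Cl)NMe2, CH2Cl2, 0 to 25 °C; then CH2N2 (3 equiv), Et2O, 0 °C
Reagents that add atoms: diazomethane, C=[N+]=[N-]
Why: Neutral acid chloride formation with the α-chloroenamine followed by acylation of diazomethane (first stage of the Arndt–Eistert sequence), base-free so that no ketene forms and C7 is not epimerised.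

Step 12
Reactants: 15 endo diazoketone
Product: 16 (7R)-7-(2-bromoacetyl)-4-hydroxy-8,8-dimethyl-3-(3-methylbutyl)bicyclo[3.3.1]non-3-ene-2,9-dione (endo, enol of the trione)
Conditions: HBr (48% aq), THF, 0 to 25 °C
Reagents that add atoms: hydrogen bromide, Br; water, O
Why: Protonation of the diazo carbon and displacement of N2 by bromide gives the bromomethyl ketone, and the same aqueous acid hydrolyses the vinylogous methyl ester to the free enolised diketone needed for step 13.

Step 13
Reactants: 16 endo bromoacetyl trione
Product: 17 caged tetraone: 8,8-dimethyl-3-(3-methylbutyl)bicyclo[3.3.1]nonane-2,4,9-trione with a C7–C10(=O)–C11H2–C3 bridge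
Conditions: Cs2CO3, MeCN (high dilution), 0 to 25 °C
Reagents that add atoms: none
Why: Intramolecular SN2 C-alkylation of the C3 diketonate by the α-bromoketone, in which the endo CH2Br sits directly under C3 while neither enolate oxygen can reach it, so C–C bond formation closes both seven-membered rings and makes C3 quaternary with the isopentyl chain exo.

Step 14
Reactants: 17 caged tetraone
Product: 19 caged 11-diazo tetraone, via trifluoroacetyl ketone 18 (not isolated)
Conditions: LiN(SiMe3)2, THF, −78 °C; CF3CO2CH2CF3; then CH3SO2N3, Et3N, H2O, MeCN, 25 °C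
Reagents that add atoms: methanesulfonyl azide, CS(=O)(=O)N=[N+]=[N-]
Why: Detrifluoroacetylative diazo transfer (Regitz type), in which C11H2 is the only enolisable position (C7 and the other α-carbons are bridgeheads or quaternary), so trifluoroacetylation and then diazo transfer with loss of the activating group place the diazo group on C11.

Step 15
Reactants: 19 caged 11-diazo tetraone
Product: 20 tetracyclic tetraone with the C11–C12 bond (cyclopentane closed, C10 ketone, C1–H, C5–H)
Conditions: Rh2(OAc)4 (1 mol%), CH2Cl2, 40 °C, slow addition of 19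
Reagents that add atoms: none
Why: Rh2(OAc)4 (divalent rhodium) takes up the diazo carbon C11 with loss of N2, and the electrophilic acyl carbenoid inserts in one concerted, hydride-transfer-like step into the tertiary C12–H of the C3 isopentyl chain, forming C11–C12. The closest known reaction type is the rhodium-catalysed intramolecular 1,5 C–H insertion of α-diazo ketones into tertiary C–H bonds, which gives cyclopentanes carrying a quaternary carbon. The cyclopentane C3–C14–C13–C12–C11 is closed by this 1,5-insertion through a six-centre transition state in which the five ring atoms are already in place, fused to the cage at C3–C11. C11 becomes a stereocentre but is not controlled here, since it lies α to the C10 ketone, is epimerisable, is made planar in step 16 and is set in step 18. The step needs site selectivity for the 1,5 tertiary C–H over the C8 methyl and bridgehead C–H bonds and over Wolff-type ring contraction. This is secured by the electron-rich tertiary C–H, the five-membered geometry, the quaternary C3 (no 1,2-hydride shift) and the primary or electron-poor character of every other C–H within reach.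

Step 16
Reactants: 20 tetracyclic tetraone
Product: 21 C10 enol triflate (C10(OSO2CF3)=C11)
Conditions: KN(SiMe3)2, THF, −78 to 0 °C; then N-(5-chloropyridin-2-yl)bis(trifluoromethanesulfonyl)imide, −78 °C
Reagents that add atoms: N-(5-chloropyridin-2-yl)-1,1,1-trifluoro-N-(trifluoromethylsulfonyl)methanesulfonamide, FC(F)(F)S(=O)(=O)N(c1ccc(Cl)cn1)S(=O)(=O)C(F)(F)F
Why: Enolate O-triflation, chemoselective because the C10 ketone is the only carbonyl that can enolise (towards C11), the other three being held between quaternary and bridgehead carbons.

Step 17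
Reactants: 21 enol triflate
Product: 22 C10=C11 alkene trione
Conditions: Pd(OAc)2 (5 mol%), PPh3, Bu3N, HCO2H, DMF, 60 °C
Reagents that add atoms: none
Why: Palladium-catalysed formate reduction of a vinyl triflate, by oxidative addition to zerovalent palladium, formate exchange, loss of CO2 and reductive elimination of C10–H, which leaves the non-enolisable ketones alone.

Step 18
Reactants: 22 alkene trione
Product: 23 tetracyclic trione (C10H2, C11–H as in the target, C1–H, C5–H)
Conditions: H2 (4 atm), Pd/C, EtOAc, 25 °C
Reagents that add atoms: none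
Why: Heterogeneous syn-hydrogenation of the trisubstituted alkene, which cannot migrate (C12 quaternary, C7 bridgehead), from the face flanked by C6H2 rather than by the equatorial C8 methyl, so H adds to C11 on the C6 side and the C12 carbon turns towards C8 as in the target.

Step 19
Reactants: 23 tetracyclic trione; 24 geranyl bromide, (E)-1-bromo-3,7-dimethylocta-2,6-diene
Product: 25 C5-geranyl tetracyclic trione
Conditions: lithium 2,2,6,6-tetramethylpiperidide (1.1 equiv), THF, −78 °C; then 24, −78 to 0 °C
Reagents that add atoms: none
Why: Bridgehead lithiation–alkylation of a bridged polyketone, in which C5–H, acidified by the C4 and C9 carbonyls, is removed in preference to C1–H because C1 is screened by the adjacent C8 methyls, and the configurationally fixed anion is alkylated with retention by the allylic bromide.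

Step 20
Reactants: 25 C5-geranyl tetracyclic trione
Product: 26 target CNP0313870.1
Conditions: lithium 2,2,6,6-tetramethylpiperidide (1.2 equiv), THF, −78 °C; then (CH3)2CHCOCl, −78 °C
Reagents that add atoms: 2-methylpropanoyl chloride, CC(C)C(Cl)=O
Why: Second bridgehead lithiation at the only remaining acidic C–H (C1) followed by C-acylation, O-acylation being impossible at a bridgehead, installs the isobutyryl group with retention.

**Compound list**

1 | (E)-pent-3-en-2-one | C/C=C/C(C)=O | starting material
2 | (E)-2-[(triisopropylsilyl)oxy]penta-1,3-diene | C=C(O[Si](C(C)C)(C(C)C)C(C)C)/C=C/C | intermediate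
3 | 2,2,2-trifluoroethyl acrylate | C=CC(=O)OCC(F)(F)F | starting material
4 | 2,2,2-trifluoroethyl (1S,2R)-2-methyl-4-[(triisopropylsilyl)oxy]cyclohex-3-ene-1-carboxylate | CC(C)[Si](C(C)C)(C(C)C)OC1=C[C@@H](C)[C@@H](C(=O)OCC(F)(F)F)CC1 | intermediate
5 | 2,2,2-trifluoroethyl (1S)-2-methyl-4-oxocyclohex-2-ene-1-carboxylate | O=C1C=C(C)[C@@H](C(=O)OCC(F)(F)F)CC1 | intermediate
6 | 2,2,2-trifluoroethyl (1S)-2,2-dimethyl-4-[(trimethylsilyl)oxy]cyclohex-3-ene-1-carboxylate | C[Si](C)(C)OC1=CC(C)(C)[C@@H](C(=O)OCC(F)(F)F)CC1 | intermediate
7 | diethyl 2-(3-methylbutyl)propanedioate | CCOC(=O)C(CCC(C)C)C(=O)OCC | starting material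
8 | 2-(3-methylbutyl)propanedioic acid | OC(=O)C(CCC(C)C)C(=O)O | intermediate
9 | 2-(3-methylbutyl)propanedioyl dichloride | ClC(=O)C(CCC(C)C)C(Cl)=O | intermediate
10 | bicyclic enol-trione, C7 trifluoroethyl ester exo (7S) | [C@H]12C[C@H](C(=O)OCC(F)(F)F)C(C)(C)[C@H](C1=O)C(=O)C(CCC(C)C)=C2O | intermediate
11 | 4-O-methyl enol ether of 10, ester exo (7S) | [C@H]12C[C@H](C(=O)OCC(F)(F)F)C(C)(C)[C@H](C1=O)C(=O)C(CCC(C)C)=C2OC | intermediate
12 | C7 epimer of 11, ester endo (7R) | [C@H]12C[C@@H](C(=O)OCC(F)(F)F)C(C)(C)[C@H](C1=O)C(=O)C(CCC(C)C)=C2OC | intermediate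
13 | endo C7 carboxylic acid (7R) | [C@H]12C[C@@H](C(=O)O)C(C)(C)[C@H](C1=O)C(=O)C(CCC(C)C)=C2OC | intermediate
14 | endo C7 acid chloride (not isolated) | [C@H]12C[C@@H](C(=O)Cl)C(C)(C)[C@H](C1=O)C(=O)C(CCC(C)C)=C2OC | intermediate
15 | endo C7 diazoacetyl methyl enol ether (7R) | [C@H]12C[C@@H](C(=O)C=[N+]=[N-])C(C)(C)[C@H](C1=O)C(=O)C(CCC(C)C)=C2OC | intermediate
16 | endo C7 bromoacetyl enol-trione (7R) | [C@H]12C[C@@H](C(=O)CBr)C(C)(C)[C@H](C1=O)C(=O)C(CCC(C)C)=C2O | intermediate
17 | caged tetraone (C10 ketone, C11H2, isopentyl on C3) | [C@@H]12C[C@H]3C(=O)C[C@@](CCC(C)C)(C1=O)C(=O)[C@@H](C2=O)C3(C)C | intermediate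
18 | 11-trifluoroacetyl caged tetraone (formed as its enolate, not isolated) | [C@@H]12C[C@H]3C(=O)C(C(=O)C(F)(F)F)[C@@](CCC(C)C)(C1=O)C(=O)[C@@H](C2=O)C3(C)C | intermediate
19 | caged 11-diazo tetraone (key-step precursor) | [C@@H]12C[C@H]3C(=O)C(=[N+]=[N-])[C@@](CCC(C)C)(C1=O)C(=O)[C@@H](C2=O)C3(C)C | intermediate
20 | tetracyclic tetraone (key-step product; C11 epimerisable, drawn as in the target) | [C@@H]12C[C@H]3C(=O)[C@@H]4C(C)(C)CC[C@]4(C1=O)C(=O)[C@@H](C2=O)C3(C)C | intermediate
21 | C10 enol triflate | [C@@H]12C[C@H]3C(OS(=O)(=O)C(F)(F)F)=C4C(C)(C)CC[C@]4(C1=O)C(=O)[C@@H](C2=O)C3(C)C | intermediate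
22 | C10=C11 alkene trione | [C@@H]12C[C@H]3C=C4C(C)(C)CC[C@]4(C1=O)C(=O)[C@@H](C2=O)C3(C)C | intermediate
23 | tetracyclic trione (C1–H, C5–H) | [C@@H]12C[C@H]3C[C@@H]4C(C)(C)CC[C@]4(C1=O)C(=O)[C@@H](C2=O)C3(C)C | intermediate
24 | geranyl bromide | CC(C)=CCC/C(C)=C/CBr | starting material
25 | C5-geranyl tetracyclic trione | CC(C)=CCC/C(C)=C/C[C@@]12C[C@H]3C[C@@H]4C(C)(C)CC[C@]4(C1=O)C(=O)[C@@H](C2=O)C3(C)C | intermediate
26 | CNP0313870.1 | CC(C)=CCC/C(C)=C/C[C@@]12C[C@H]3C[C@@H]4C(C)(C)CC[C@]4(C1=O)C(=O)[C@@](C(=O)C(C)C)(C2=O)C3(C)C | target

**Step count and risks**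

Total step count: 20. Longest linear sequence: 18 steps (steps 1–4 and 7–20, from pent-3-en-2-one); steps 5–6 are the side branch to 9.

Steps most likely to fail:

Step 9 (C7 inversion). The C7–H of 11 points into the fold of ring A, so deprotonation may stay incomplete at low temperature, or protonation may occur on both faces and return exo ester. The fallback sets out from 11 and comes back at 13. The exo ester is saponified (LiOH, THF–H2O) to the exo acid F1, which is converted with Me2C=C(Cl)NMe2 into the exo acid chloride F2. Et3N (toluene, 25–60 °C) dehydrochlorinates this to the ketene F3, in which C7 is planar without any strong base. Water added at −78 °C gives the ene-1,1-diol, and C-protonation on its exo face delivers the endo acid 13, so the hydrolysis of the hindered endo ester in step 10 is avoided as well.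

Step 15 (key C–H insertion). The carbenoid, held between the quaternary C3 and the cage, may insert into a C8 methyl C–H, dimerise or contract the ring before it reaches C12–H. The fallback sets out from 17 and comes back at 20, and forms the C11–C12 bond by polar rather than carbenoid chemistry. Methyl(trifluoromethyl)dioxirane hydroxylates the remote, electron-rich tertiary C12–H of 17 to the tertiary alcohol F4. Concentrated HCl converts this into the tertiary chloride F5. Me3SiOSO2CF3/Et3N then turns the only enolisable ketone (C10) into the silyl enol ether F6. TiCl4 (CH2Cl2, −78 °C) ionises the chloride and the enol ether carbon C11 captures the C12 cation (Lewis-acid α-tert-alkylation of a silyl enol ether), giving 20.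

Step 19 (bridgehead geranylation). In the rigid cage the C5 anion gains little enolate stabilisation, so deprotonation may be slow or reversible, the anion may decompose before it is alkylated, or C1 may compete. The fallback sets out from 23 and comes back at 25. The deprotonation is run with Me3SiCl already present (internal quench), which traps the bridgehead anion as it forms as the C5 silane F7. This α-silyl ketone is then cleaved with (Me2N)3S+ Me3SiF2− in the presence of 24, so the carbanion equivalent is released under non-basic conditions and alkylated to 25.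

Further compounds
F1 | step 9 | exo C7 carboxylic acid, 4-methyl enol ether (7S) | [C@H]12C[C@H](C(=O)O)C(C)(C)[C@H](C1=O)C(=O)C(CCC(C)C)=C2OC
F2 | step 9 | exo C7 acid chloride, 4-methyl enol ether (7S) | [C@H]12C[C@H](C(=O)Cl)C(C)(C)[C@H](C1=O)C(=O)C(CCC(C)C)=C2OC
F3 | step 9 | C7 ketene, 4-methyl enol ether | [C@H]12CC(=C=O)C(C)(C)[C@H](C1=O)C(=O)C(CCC(C)C)=C2OC
F4 | step 15 | caged tetraone with 3-hydroxy-3-methylbutyl chain on C3 | [C@@H]12C[C@H]3C(=O)C[C@@](CCC(C)(C)O)(C1=O)C(=O)[C@@H](C2=O)C3(C)C
F5 | step 15 | caged tetraone with 3-chloro-3-methylbutyl chain on C3 | [C@@H]12C[C@H]3C(=O)C[C@@](CCC(C)(C)Cl)(C1=O)C(=O)[C@@H](C2=O)C3(C)C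
F6 | step 15 | C10 trimethylsilyl enol ether of the tertiary chloride | [C@@H]12C[C@H]3C(O[Si](C)(C)C)=C[C@@](CCC(C)(C)Cl)(C1=O)C(=O)[C@@H](C2=O)C3(C)C
F7 | step 19 | C5-trimethylsilyl tetracyclic trione | C[Si](C)(C)[C@@]12C[C@H]3C[C@@H]4C(C)(C)CC[C@]4(C1=O)C(=O)[C@@H](C2=O)C3(C)C
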